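**Plan**

1. Retrosynthesis (decalin numbered as in the naphthalene name, C-1 to C-8a): the two acids come from methyl esters and the C-3 alcohol from a C-3 ketone. This 3-oxodecalin is cut at C-1–C-2 and C-4a–C-8a together.
2. Enabling feature: ring A is a cyclohexanone with its carbonyl at C-3, and C-1 (quaternary, CH3/CO2Me) sits next to the ring-fusion CH C-8a. C-2/C-3/C-4/C-4a are therefore a 2-silyloxydiene and C-1/C-8a an (E)-2-methylenoate; C-5 to C-8 of ring B are a four-carbon tether, so one intramolecular Diels–Alder reaction closes rings A and B at once.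
3. The acyclic triene is traced back by Wittig olefination, two Claisen rearrangements and an alkynylation to methyl geranate, which supplies the side chain with its (E)-enoate.
4. Forward order: chain assembly, with C-5 set by Eschenmoser–Claisen chirality transfer from a catalytically made (R)-carbinol; then diene and dienophile are unveiled, both rings form together, the C-3 ketone is reduced and the esters are cleaved.
5. Stereochemistry: C-5 from the carbinol; C-1, C-4a and C-8a from the alkene geometries and the endo, chair-tether transition state steered by C-5; C-3 from equatorial hydride attack enforced by the two syn-axial methyl groups.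

Key step: step 11

Remark: methyl geranate is taken as the commercial pure (2E) isomer.
Remark: (S,S)-ProPhenol is taken to deliver the alkynyl group to the Si face of enal 3 (8R carbinol); if the sense is the reverse, the commercial (R,R)-ligand is used.

**Route**

Step 1
Reactants: 1 methyl geranate, methyl (2E)-3,7-dimethylocta-2,6-dienoate
Product: 3 methyl (2E,6E)-3,7-dimethyl-8-oxoocta-2,6-dienoate, via allylic alcohol 2 (not isolated)
Conditions: SeO2 (1.2 equiv), 1,4-dioxane–H2O (30:1), 80 °C
Reagents that add atoms: selenium dioxide, O=[Se]=O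
Why: Riley allylic oxidation (ene reaction with SeO2, [2,3]-sigmatropic shift, then further oxidation of allylic alcohol 2) should occur at the (E)-methyl group of the electron-rich 6,7-alkene and give the (E)-enal, the conjugated 2,3-alkene being deactivated.

Step 2
Reactants: 3 methyl (2E,6E)-3,7-dimethyl-8-oxoocta-2,6-dienoate
Product: 4 methyl (2E,6E,8R)-8-hydroxy-3,7-dimethyl-10-(trimethylsilyl)deca-2,6-dien-9-ynoate
Conditions: HC≡CSiMe3 (3 equiv), Me2Zn (3 equiv), (S,S)-ProPhenol (10 mol%), Ph3P=O (20 mol%), toluene, 0 °C; then H2O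
Reagents that add atoms: ethynyltrimethylsilane, C#C[Si](C)(C)C
Why: Dinuclear-zinc ProPhenol-catalysed enantioselective alkynylation of an enal, in which the zinc acetylide formed in situ adds 1,2 to the aldehyde on the Si face inside the chiral pocket to set the (8R) carbinol, the unsaturated ester being inert to alkynylzinc reagents.

Step 3
Reactants: 4 methyl (2E,6E,8R)-8-hydroxy-3,7-dimethyl-10-(trimethylsilyl)deca-2,6-dien-9-ynoate
Product: 6 methyl (2E,6S,7E)-6-[2-(dimethylamino)-2-oxoethyl]-3,7-dimethyl-10-(trimethylsilyl)deca-2,7-dien-9-ynoate, via ketene N,O-acetal 5 (not isolated)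
Conditions: MeC(OMe)2NMe2 (4 equiv), xylene, 135 °C, MeOH distilled off
Reagents that add atoms: 1,1-dimethoxy-N,N-dimethylethanamine, CC(OC)(OC)N(C)C
Why: Eschenmoser–Claisen rearrangement, in which ketene N,O-acetal 5 rearranges suprafacially through a chair transition state with the alkynyl group equatorial (an axial one would clash with NMe2), giving the (E)-trisubstituted enyne and transferring the (8R) carbinol chirality to the new (6S) stereocentre, while the silyl-capped alkyne terminus is too hindered for a competing propargylic shift.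

Step 4
Reactants: 6 methyl (2E,6S,7E)-6-[2-(dimethylamino)-2-oxoethyl]-3,7-dimethyl-10-(trimethylsilyl)deca-2,7-dien-9-ynoate
Product: 7 methyl (2E,6S,7E)-3,7-dimethyl-6-(2-oxoethyl)-10-(trimethylsilyl)deca-2,7-dien-9-ynoate
Conditions: Cp2Zr(H)Cl (1.6 equiv), THF, rt, 20 min; then H2O, silica gel
Reagents that add atoms: none
Why: Chemoselective partial reduction of a tertiary amide by hydrozirconation of its C=O bond to a zirconated hemiaminal that releases the aldehyde only on work-up, so that over-reduction is avoided and the methyl ester is left alone.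

Step 5
Reactants: 7 methyl (2E,6S,7E)-3,7-dimethyl-6-(2-oxoethyl)-10-(trimethylsilyl)deca-2,7-dien-9-ynoate
Product: 8 methyl (2E,6R,7E)-3,7-dimethyl-6-(3-oxoprop-1-en-2-yl)-10-(trimethylsilyl)deca-2,7-dien-9-ynoate
Conditions: aq. CH2O (37%, 1.2 equiv), pyrrolidine (10 mol%), EtCO2H (10 mol%), i-PrOH, 45 °C
Reagents that add atoms: formaldehyde, C=O
Why: Amine-catalysed Mannich condensation of the aldehyde with formaldehyde (α-methylenation by enamine addition to the iminium ion and β-elimination of the amine) should give the 2-substituted acrolein, and the adjacent stereocentre is not vinylogously acidic in this cross-conjugated enal and should keep its configuration (the descriptor changes only by priority).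

Step 6
Reactants: 8 methyl (2E,6R,7E)-3,7-dimethyl-6-(3-oxoprop-1-en-2-yl)-10-(trimethylsilyl)deca-2,7-dien-9-ynoate
Product: 9 methyl (2E,6R,7E)-6-(3-hydroxyprop-1-en-2-yl)-3,7-dimethyl-10-(trimethylsilyl)deca-2,7-dien-9-ynoate
Conditions: NaBH4 (1.0 equiv), CeCl3·7H2O (1.1 equiv), MeOH, −40 °C
Reagents that add atoms: none
Why: Luche reduction, in which CeCl3-mediated 1,2-delivery of hydride to the enal gives the 2-substituted allylic alcohol without touching the ester, the silylalkyne or the stereocentre.

Step 7
Reactants: 9 methyl (2E,6R,7E)-6-(3-hydroxyprop-1-en-2-yl)-3,7-dimethyl-10-(trimethylsilyl)deca-2,7-dien-9-ynoate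
Product: 10 methyl (2E,6R,7E)-6-[3-(ethenyloxy)prop-1-en-2-yl]-3,7-dimethyl-10-(trimethylsilyl)deca-2,7-dien-9-ynoate
Conditions: CH2=CHOBu (20 equiv), Pd(OCOCF3)2 (2 mol%), 4,7-diphenyl-1,10-phenanthroline (2 mol%), Et3N (10 mol%), 75 °C, air
Reagents that add atoms: butyl vinyl ether, C=COCCCC
Why: Divalent-palladium-catalysed transfer vinylation (transetherification with excess alkyl vinyl ether) should convert the primary allylic alcohol into the allyl vinyl ether under nearly neutral conditions.

Step 8
Reactants: 10 methyl (2E,6R,7E)-6-[3-(ethenyloxy)prop-1-en-2-yl]-3,7-dimethyl-10-(trimethylsilyl)deca-2,7-dien-9-ynoate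
Product: 12 methyl (2E,6S,7E)-6-[(5E)-7-methoxy-6-methyl-7-oxohepta-1,5-dien-2-yl]-3,7-dimethyl-10-(trimethylsilyl)deca-2,7-dien-9-ynoate, via aldehyde 11 (not isolated)
Conditions: Ph3P=C(CH3)CO2Me (1.5 equiv), toluene, 140 °C, sealed tube
Reagents that add atoms: methyl 2-(triphenyl-λ5-phosphanylidene)propanoate, COC(=O)C(C)=P(c1ccccc1)(c1ccccc1)c1ccccc1
Why: Aliphatic Claisen rearrangement of the 2-substituted allyl vinyl ether gives aldehyde 11 with the 1,1-disubstituted alkene in place (both allyl termini are CH2, so no stereochemical issue arises), and Wittig olefination in the same flask with the stabilised α-methyl ylide should give the (E)-2-methylenoate.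

Step 9
Reactants: 12 methyl (2E,6S,7E)-6-[(5E)-7-methoxy-6-methyl-7-oxohepta-1,5-dien-2-yl]-3,7-dimethyl-10-(trimethylsilyl)deca-2,7-dien-9-ynoate
Product: 14 methyl (2E,6S,7E)-6-[(5E)-7-methoxy-6-methyl-7-oxohepta-1,5-dien-2-yl]-3,7-dimethyl-9-oxodeca-2,7-dienoate, via terminal enyne 13 (not isolated)
Conditions: AgOSO2CF3 (10 mol%), Ph3PAuCl (3 mol%), acetone–H2O (10:1), 45 °C
Reagents that add atoms: water, O
Why: Silver-catalysed protodesilylation of the alkynylsilane followed by monovalent-gold-catalysed Markovnikov hydration of the terminal alkyne of the conjugated enyne should place the oxygen on the internal carbon and give the (E)-methyl enone, the (E)-alkene geometry keeping the other alkenes out of reach for cycloisomerisation.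

Step 10
Reactants: 14 methyl (2E,6S,7E)-6-[(5E)-7-methoxy-6-methyl-7-oxohepta-1,5-dien-2-yl]-3,7-dimethyl-9-oxodeca-2,7-dienoate
Product: 15 methyl (2E,6S,7E)-9-[(tert-butyldimethylsilyl)oxy]-6-[(5E)-7-methoxy-6-methyl-7-oxohepta-1,5-dien-2-yl]-3,7-dimethyldeca-2,7,9-trienoate
Conditions: TBSOTf (1.3 equiv), Et3N (2.5 equiv), CH2Cl2, −78 → 0 °C
Reagents that add atoms: tert-butyldimethylsilyl trifluoromethanesulfonate, CC(C)(C)[Si](C)(C)OS(=O)(=O)C(F)(F)F
Why: Soft enolisation, in which O-silylation of the enone and kinetic deprotonation of the resulting oxocarbenium ion at the methyl group give the cross-conjugated 2-silyloxy-1,3-diene, the esters not being enolised by Et3N.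

Step 11
Reactants: 15 methyl (2E,6S,7E)-9-[(tert-butyldimethylsilyl)oxy]-6-[(5E)-7-methoxy-6-methyl-7-oxohepta-1,5-dien-2-yl]-3,7-dimethyldeca-2,7,9-trienoate
Product: 17 methyl (1R,4aR,5S,8aR)-5-[(3E)-5-methoxy-3-methyl-5-oxopent-3-en-1-yl]-1,4a-dimethyl-6-methylidene-3-oxodecahydronaphthalene-1-carboxylate, via silyl enol ether 16 (not isolated)
Conditions: toluene (5 mM), BHT (10 mol%), 180 °C, base-washed sealed tube; then 0.5 M aq. HCl, THF, rt
Reagents that add atoms: none
Why: Thermal, concerted but asynchronous [4+2] cycloaddition between the 2-silyloxy-1,3-diene and the tethered (E)-2-methylenoate of 15, the closest known reaction type being the type 1 intramolecular Diels–Alder reaction of 1,7,9-decatrienes carrying a 2-silyloxydiene and a terminal ester, followed by acid hydrolysis of silyl enol ether 16 to ketone 17. Ring A is closed as the new cyclohexene by both σ bonds (diene CH2 terminus to the ester α-carbon, C-2–C-1; methyl-bearing diene terminus to the enoate β-carbon, C-4a–C-8a), and ring B is closed by the second of these bonds in the fused mode through the four-carbon tether C-5 to C-8, which also overrides the normal regiochemical preference of a 2-silyloxydiene. C-1 and C-8a are tied stereospecifically by suprafacial addition to the (E)-enoate (CO2Me cis to H-8a, CH3 cis to C-8), and C-4a follows from the (E)-diene reacting through the ester-endo transition state with a chair-like tether, which gives the trans ring fusion with the C-1 and C-4a methyl groups cis. The absolute sense comes from the existing C-5 stereocentre, whose side chain takes the equatorial position on the forming ring B so that H-5 ends anti to the C-4a methyl group. The step thus needs endo and π-facial selectivity; the first should be secured by secondary overlap of the ester with the diene and by both reacting termini being equatorial on the tether (the sp2 C-6 removes one syn-axial hydrogen from the axial methyl group), the second by avoidance of a syn-axial side chain. The side-chain 3-methylenoate should not compete because it is β,β-disubstituted and could only be reached through a three-atom tether with formation of two adjacent quaternary carbons, and the 1,1-disubstituted alkene is unactivated.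

Step 12
Reactants: 17 methyl (1R,4aR,5S,8aR)-5-[(3E)-5-methoxy-3-methyl-5-oxopent-3-en-1-yl]-1,4a-dimethyl-6-methylidene-3-oxodecahydronaphthalene-1-carboxylate
Product: 18 methyl (1R,3S,4aR,5S,8aR)-3-hydroxy-5-[(3E)-5-methoxy-3-methyl-5-oxopent-3-en-1-yl]-1,4a-dimethyl-6-methylidenedecahydronaphthalene-1-carboxylate
Conditions: LiBH(s-Bu)3 (1.3 equiv), THF, −78 °C; then H2O
Reagents that add atoms: none
Why: Ketone reduction with a bulky trialkylborohydride, in which the axial (β) trajectory at C-3 is blocked by the two syn-axial methyl groups on C-1 and C-4a, so that hydride enters equatorially from the α face and gives the axial (3S) alcohol, the esters and the hindered enoate being inert at −78 °C.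

Step 13
Reactants: 18 methyl (1R,3S,4aR,5S,8aR)-3-hydroxy-5-[(3E)-5-methoxy-3-methyl-5-oxopent-3-en-1-yl]-1,4a-dimethyl-6-methylidenedecahydronaphthalene-1-carboxylate
Product: 19 (1R,3S,4aR,5S,8aR)-5-[(3E)-4-carboxy-3-methylbut-3-en-1-yl]-3-hydroxy-1,4a-dimethyl-6-methylidenedecahydronaphthalene-1-carboxylic acid
Conditions: KOH (12 equiv), DMSO–H2O (10:1), 60 °C; then aq. HCl to pH 2
Reagents that add atoms: potassium hydroxide, [K+].[OH-]
Why: Saponification by acyl–oxygen cleavage, in which poorly solvated hydroxide in aqueous DMSO should also attack the neopentyl-type equatorial ester on C-1, the side-chain ester being cleaved first to a carboxylate that resists isomerisation.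

**Compound list**

1 | methyl geranate, methyl (2E)-3,7-dimethylocta-2,6-dienoate | CC(C)=CCC/C(C)=C/C(=O)OC | starting material
2 | methyl (2E,6E)-8-hydroxy-3,7-dimethylocta-2,6-dienoate | COC(=O)/C=C(C)/CC/C=C(C)/CO | intermediate
3 | methyl (2E,6E)-3,7-dimethyl-8-oxoocta-2,6-dienoate | COC(=O)/C=C(C)/CC/C=C(C)/C=O | intermediate
4 | methyl (2E,6E,8R)-8-hydroxy-3,7-dimethyl-10-(trimethylsilyl)deca-2,6-dien-9-ynoate | COC(=O)/C=C(C)/CC/C=C(C)/[C@@H](O)C#C[Si](C)(C)C | intermediate
5 | methyl (2E,6E,8R)-8-{[1-(dimethylamino)ethenyl]oxy}-3,7-dimethyl-10-(trimethylsilyl)deca-2,6-dien-9-ynoate | C=C(N(C)C)O[C@@H](C#C[Si](C)(C)C)/C(C)=C/CC/C(C)=C/C(=O)OC | intermediate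
6 | methyl (2E,6S,7E)-6-[2-(dimethylamino)-2-oxoethyl]-3,7-dimethyl-10-(trimethylsilyl)deca-2,7-dien-9-ynoate | CN(C)C(=O)C[C@H](CC/C(C)=C/C(=O)OC)/C(C)=C/C#C[Si](C)(C)C | intermediate
7 | methyl (2E,6S,7E)-3,7-dimethyl-6-(2-oxoethyl)-10-(trimethylsilyl)deca-2,7-dien-9-ynoate | O=CC[C@H](CC/C(C)=C/C(=O)OC)/C(C)=C/C#C[Si](C)(C)C | intermediate
8 | methyl (2E,6R,7E)-3,7-dimethyl-6-(3-oxoprop-1-en-2-yl)-10-(trimethylsilyl)deca-2,7-dien-9-ynoate | O=CC(=C)[C@H](CC/C(C)=C/C(=O)OC)/C(C)=C/C#C[Si](C)(C)C | intermediate
9 | methyl (2E,6R,7E)-6-(3-hydroxyprop-1-en-2-yl)-3,7-dimethyl-10-(trimethylsilyl)deca-2,7-dien-9-ynoate | OCC(=C)[C@H](CC/C(C)=C/C(=O)OC)/C(C)=C/C#C[Si](C)(C)C | intermediate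
10 | methyl (2E,6R,7E)-6-[3-(ethenyloxy)prop-1-en-2-yl]-3,7-dimethyl-10-(trimethylsilyl)deca-2,7-dien-9-ynoate | C=COCC(=C)[C@H](CC/C(C)=C/C(=O)OC)/C(C)=C/C#C[Si](C)(C)C | intermediate
11 | methyl (2E,6S,7E)-3,7-dimethyl-6-(5-oxopent-1-en-2-yl)-10-(trimethylsilyl)deca-2,7-dien-9-ynoate | O=CCCC(=C)[C@H](CC/C(C)=C/C(=O)OC)/C(C)=C/C#C[Si](C)(C)C | intermediate
12 | methyl (2E,6S,7E)-6-[(5E)-7-methoxy-6-methyl-7-oxohepta-1,5-dien-2-yl]-3,7-dimethyl-10-(trimethylsilyl)deca-2,7-dien-9-ynoate | COC(=O)/C(C)=C/CCC(=C)[C@H](CC/C(C)=C/C(=O)OC)/C(C)=C/C#C[Si](C)(C)C | intermediate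
13 | methyl (2E,6S,7E)-6-[(5E)-7-methoxy-6-methyl-7-oxohepta-1,5-dien-2-yl]-3,7-dimethyldeca-2,7-dien-9-ynoate | COC(=O)/C(C)=C/CCC(=C)[C@H](CC/C(C)=C/C(=O)OC)/C(C)=C/C#C | intermediate
14 | methyl (2E,6S,7E)-6-[(5E)-7-methoxy-6-methyl-7-oxohepta-1,5-dien-2-yl]-3,7-dimethyl-9-oxodeca-2,7-dienoate | COC(=O)/C(C)=C/CCC(=C)[C@H](CC/C(C)=C/C(=O)OC)/C(C)=C/C(C)=O | intermediate
15 | methyl (2E,6S,7E)-9-[(tert-butyldimethylsilyl)oxy]-6-[(5E)-7-methoxy-6-methyl-7-oxohepta-1,5-dien-2-yl]-3,7-dimethyldeca-2,7,9-trienoate | COC(=O)/C(C)=C/CCC(=C)[C@H](CC/C(C)=C/C(=O)OC)/C(C)=C/C(=C)O[Si](C)(C)C(C)(C)C | intermediate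
16 | methyl (1R,4aR,5S,8aR)-3-[(tert-butyldimethylsilyl)oxy]-5-[(3E)-5-methoxy-3-methyl-5-oxopent-3-en-1-yl]-1,4a-dimethyl-6-methylidene-1,2,4a,5,6,7,8,8a-octahydronaphthalene-1-carboxylate | C=C1CC[C@@H]2[C@](C)(C=C(O[Si](C)(C)C(C)(C)C)C[C@@]2(C)C(=O)OC)[C@H]1CC/C(C)=C/C(=O)OC | intermediate
17 | methyl (1R,4aR,5S,8aR)-5-[(3E)-5-methoxy-3-methyl-5-oxopent-3-en-1-yl]-1,4a-dimethyl-6-methylidene-3-oxodecahydronaphthalene-1-carboxylate | C=C1CC[C@@H]2[C@](C)(CC(=O)C[C@@]2(C)C(=O)OC)[C@H]1CC/C(C)=C/C(=O)OC | intermediate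
18 | methyl (1R,3S,4aR,5S,8aR)-3-hydroxy-5-[(3E)-5-methoxy-3-methyl-5-oxopent-3-en-1-yl]-1,4a-dimethyl-6-methylidenedecahydronaphthalene-1-carboxylate | C=C1CC[C@@H]2[C@](C)(C[C@H](O)C[C@@]2(C)C(=O)OC)[C@H]1CC/C(C)=C/C(=O)OC | intermediate
19 | (1R,3S,4aR,5S,8aR)-5-[(3E)-4-carboxy-3-methylbut-3-en-1-yl]-3-hydroxy-1,4a-dimethyl-6-methylidenedecahydronaphthalene-1-carboxylic acid | C=C1CC[C@@H]2[C@](C)(C[C@H](O)C[C@@]2(C)C(=O)O)[C@H]1CC/C(C)=C/C(=O)O | target

**Step count and risks**

Total step count: 13. Longest linear sequence: 13 steps (fully linear from 1).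

Steps most likely to fail:

1. Step 11. The cycloaddition may pass in part through the ester-exo (cis-fused) or the axial-side-chain transition state, and a [1,5]-hydrogen shift from the inside methyl group of the diene may outrun ring closure at 180 °C. Fallback: leave the thermal pericyclic mode for a Lewis-acid-promoted, charge-accelerated cyclisation at low temperature. Setting out from enone 14, i-Pr3SiOSO2CF3 and Et3N should give the more acid-stable dienol ether methyl (2E,6S,7E)-6-[(5E)-7-methoxy-6-methyl-7-oxohepta-1,5-dien-2-yl]-3,7-dimethyl-9-[(triisopropylsilyl)oxy]deca-2,7,9-trienoate F1. Me2AlCl (1.2 equiv, CH2Cl2, −78 → −20 °C) binds the ester of the (E)-2-methylenoate, which enforces the ester-endo transition state and lets ring closure run far below the temperature of the hydrogen shift. This should give methyl (1R,4aR,5S,8aR)-5-[(3E)-5-methoxy-3-methyl-5-oxopent-3-en-1-yl]-1,4a-dimethyl-6-methylidene-3-[(triisopropylsilyl)oxy]-1,2,4a,5,6,7,8,8a-octahydronaphthalene-1-carboxylate F2. Aqueous HCl in THF then comes back to the route at ketone 17.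

2. Step 2. Enantiofacial discrimination on the α-branched enal may be insufficient, or the sense of induction may be the reverse of the one assumed. Fallback: replace the enantioselective addition by an enantioselective ketone reduction. Setting out from enal 3, LiC≡CSiMe3 (THF, −78 °C) should give racemic methyl (2E,6E)-8-hydroxy-3,7-dimethyl-10-(trimethylsilyl)deca-2,6-dien-9-ynoate F3. MnO2 (CH2Cl2, rt) oxidises it to methyl (2E,6E)-3,7-dimethyl-8-oxo-10-(trimethylsilyl)deca-2,6-dien-9-ynoate F4. CBS reduction with the (R)-Me-CBS oxazaborolidine and catecholborane (toluene, −78 °C), in which the α-branched alkenyl group acts as the large and the alkynyl group as the small substituent, should come back to the route at (8R)-carbinol 4.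

3. Step 13. Hydroxide may attack the hindered C-1 ester too slowly, and forcing the acyl substitution may shift or isomerise the side-chain double bond. Fallback: cleave the esters at the O–CH3 bond instead of the acyl carbon. Setting out from hydroxy diester 18, LiSCH2CH2CH3 (excess) in HMPA at rt demethylates both esters by SN2 attack on the methyl groups, and acidification comes back to the route at target 19; no compound outside the list is made (F0).

Further compounds
F1 | step 11 | methyl (2E,6S,7E)-6-[(5E)-7-methoxy-6-methyl-7-oxohepta-1,5-dien-2-yl]-3,7-dimethyl-9-[(triisopropylsilyl)oxy]deca-2,7,9-trienoate | COC(=O)/C(C)=C/CCC(=C)[C@H](CC/C(C)=C/C(=O)OC)/C(C)=C/C(=C)O[Si](C(C)C)(C(C)C)C(C)C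
F2 | step 11 | methyl (1R,4aR,5S,8aR)-5-[(3E)-5-methoxy-3-methyl-5-oxopent-3-en-1-yl]-1,4a-dimethyl-6-methylidene-3-[(triisopropylsilyl)oxy]-1,2,4a,5,6,7,8,8a-octahydronaphthalene-1-carboxylate | C=C1CC[C@@H]2[C@](C)(C=C(O[Si](C(C)C)(C(C)C)C(C)C)C[C@@]2(C)C(=O)OC)[C@H]1CC/C(C)=C/C(=O)OC
F3 | step 2 | racemic methyl (2E,6E)-8-hydroxy-3,7-dimethyl-10-(trimethylsilyl)deca-2,6-dien-9-ynoate | COC(=O)/C=C(C)/CC/C=C(C)/C(O)C#C[Si](C)(C)C
F4 | step 2 | methyl (2E,6E)-3,7-dimethyl-8-oxo-10-(trimethylsilyl)deca-2,6-dien-9-ynoate | COC(=O)/C=C(C)/CC/C=C(C)/C(=O)C#C[Si](C)(C)C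
F0 | step 13 | none | none
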